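**Retrosynthetic overview**
1. Target 28 comes from allyl ester 27 (deallylation) and triol 26 (acylation at O3 and O19 only). The side chain C12–C16 comes from methyl ketone 23 by Horner–Wadsworth–Emmons olefination, and 23 from C11 bromide 20 and acetoacetate.
2. Feature used: ring B (C5–C10) carries a tetrasubstituted C8=C9 alkene (C17 methyl on C8, C11 on C9) 1,4 to the C6 oxygen and next to quaternary C10. With C6 masked as a C5=C6 silyl enol ether, ring B is a 1,4-cyclohexadiene, the retron of an alkyne Diels–Alder reaction.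
3. Key disconnection: C7–C8 and C9–C10, giving the ring A 2-silyloxydiene 14 (C10=C5–C6(OTBS)=C7) and methyl but-2-ynoate 15.
4. Diene 14 comes from enone 13, from enol triflate 10 and stannane 11, from ring A ketone 8, from 2-methylcyclohexane-1,3-dione 1 (hydroxymethylation; oxazaborolidine desymmetrisation fixes C4; Evans–Tishchenko reduction sets the 3α-oxygen trans to C19).
5. Ring order: ring A is taken from the dione; ring B is closed by the cycloaddition.

Key step: step 12

Remarks: Labdane numbering is used for ring atoms throughout (C18 = 4α-methyl, C19 = 4β-CH2O, C20 = 10β-methyl, C17 = methyl on C8). TBS = tert-butyldimethylsilyl, TBSO = tert-butyldimethylsilyloxy. The C19 oxygen is carried as a TBS ether so that O3 and O19 are freed together late in the route.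
Assumption: in the oxazaborolidine reduction of dione 3 the hydride is taken to enter anti to the larger CH2OTBS branch, as with other 2-alkyl-2-methylcyclohexane-1,3-diones, so that the new hydroxyl of 4 is cis to CH2OTBS.

**Route**

Step 1
Reactants: 1 2-methylcyclohexane-1,3-dione
Product: 2 2-(hydroxymethyl)-2-methylcyclohexane-1,3-dione
Conditions: 37 % aq. HCHO, Et3N (cat.), THF/H2O, rt
Reagents that add atoms: formaldehyde, C=O
Why: Aldol addition (hydroxymethylation) of the dione enolate to formaldehyde at C2, the only carbon nucleophilic site, builds the quaternary carbon that becomes C4; the product is still prochiral.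

Step 2
Reactants: 2 2-(hydroxymethyl)-2-methylcyclohexane-1,3-dione
Product: 3 2-[(tert-butyldimethylsilyloxy)methyl]-2-methylcyclohexane-1,3-dione
Conditions: TBSCl, imidazole, DMF, 0 °C to rt
Reagents that add atoms: tert-butyldimethylsilyl chloride, CC(C)(C)[Si](C)(C)Cl
Why: Silylation of the primary alcohol under weakly basic conditions avoids retro-aldol loss of formaldehyde and makes the CH2O branch the bulkier substituent on the quaternary carbon.

Step 3
Reactants: 3 2-[(tert-butyldimethylsilyloxy)methyl]-2-methylcyclohexane-1,3-dione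
Product: 4 (2R,3R)-2-[(tert-butyldimethylsilyloxy)methyl]-3-hydroxy-2-methylcyclohexan-1-one
Conditions: (S)-Me-CBS oxazaborolidine [(S)-1-methyl-3,3-diphenyl-tetrahydro-1H,3H-pyrrolo[1,2-c][1,3,2]oxazaborole] (20 mol %), catecholborane, toluene, −60 °C; MeOH, then aq. work-up
Reagents that add atoms: none
Why: Corey–Bakshi–Shibata reduction desymmetrises the dione: the catalyst fixes the carbinol as R (quaternary carbon as the large group) and the hydride should enter anti to CH2OTBS, so one enantiotopic carbonyl is reduced and the quaternary carbon (later C4) becomes a stereocentre with the hydroxyl (on the later C5) cis to CH2OTBS.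

Step 4
Reactants: 4 (2R,3R)-2-[(tert-butyldimethylsilyloxy)methyl]-3-hydroxy-2-methylcyclohexan-1-one
Product: 5 (1R,2S,3R)-2-[(tert-butyldimethylsilyloxy)methyl]-3-hydroxy-2-methylcyclohexyl acetate
Conditions: MeCHO (excess), SmI2 (30 mol %), THF, −10 °C
Reagents that add atoms: acetaldehyde, CC=O
Why: Evans–Tishchenko reduction: the hemiacetal of the hydroxyl with acetaldehyde, bound to trivalent samarium, passes its hydride to the ketone through a six-membered transition state from the face of that oxygen, so the new hydroxyl (C3–O) is 1,3-anti to the acetoxy group and therefore trans to CH2OTBS, and the two ring oxygens leave the step differentiated.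

Step 5
Reactants: 5 (1R,2S,3R)-2-[(tert-butyldimethylsilyloxy)methyl]-3-hydroxy-2-methylcyclohexyl acetate
Product: 6 (1R,2R,3R)-3-(tert-butyldimethylsilyloxy)-2-[(tert-butyldimethylsilyloxy)methyl]-2-methylcyclohexyl acetate
Conditions: TBSOTf, 2,6-lutidine, CH2Cl2, −78 to 0 °C
Reagents that add atoms: tert-butyldimethylsilyl trifluoromethanesulfonate, CC(C)(C)[Si](C)(C)OS(=O)(=O)C(F)(F)F
Why: Silylation of the hindered secondary alcohol with the silyl triflate and a non-nucleophilic base caps the C3 oxygen without acyl migration.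

Step 6
Reactants: 6 (1R,2R,3R)-3-(tert-butyldimethylsilyloxy)-2-[(tert-butyldimethylsilyloxy)methyl]-2-methylcyclohexyl acetate
Product: 7 (1R,2R,3R)-3-(tert-butyldimethylsilyloxy)-2-[(tert-butyldimethylsilyloxy)methyl]-2-methylcyclohexan-1-ol
Conditions: K2CO3 (cat.), MeOH, rt
Reagents that add atoms: none
Why: Base-catalysed methanolysis (transesterification) removes the acetate while both silyl ethers stay in place.

Step 7
Reactants: 7 (1R,2R,3R)-3-(tert-butyldimethylsilyloxy)-2-[(tert-butyldimethylsilyloxy)methyl]-2-methylcyclohexan-1-ol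
Product: 8 (2S,3R)-3-(tert-butyldimethylsilyloxy)-2-[(tert-butyldimethylsilyloxy)methyl]-2-methylcyclohexan-1-one
Conditions: Dess–Martin periodinane, CH2Cl2, rt
Reagents that add atoms: none
Why: Dess–Martin oxidation turns the C5 carbinol into the ketone under neutral conditions, leaving ring A with 3α-OTBS, 4β-CH2OTBS and 4α-CH3 and no epimerisable centre.

Step 8
Reactants: 8 (2S,3R)-3-(tert-butyldimethylsilyloxy)-2-[(tert-butyldimethylsilyloxy)methyl]-2-methylcyclohexan-1-one
Product: 9 (2S,3R,6RS)-3-(tert-butyldimethylsilyloxy)-2-[(tert-butyldimethylsilyloxy)methyl]-2,6-dimethylcyclohexan-1-one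
Conditions: LiN(iPr)2, THF, −78 °C; MeI, −78 to 0 °C
Reagents that add atoms: iodomethane, CI
Why: Enolate alkylation at C10, the only enolisable position because C4 is quaternary, installs the future C20 methyl; the C10 configuration is irrelevant since it becomes sp2 in the next step.

Step 9
Reactants: 9 (2S,3R,6RS)-3-(tert-butyldimethylsilyloxy)-2-[(tert-butyldimethylsilyloxy)methyl]-2,6-dimethylcyclohexan-1-one
Product: 10 (5R,6S)-5-(tert-butyldimethylsilyloxy)-6-[(tert-butyldimethylsilyloxy)methyl]-2,6-dimethylcyclohex-1-en-1-yl trifluoromethanesulfonate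
Conditions: KN(SiMe3)2, THF, −78 °C; PhNTf2, −78 °C to rt
Reagents that add atoms: N-phenylbis(trifluoromethanesulfonimide), O=S(=O)(N(c1ccccc1)S(=O)(=O)C(F)(F)F)C(F)(F)F
Why: Deprotonation can only give the tetrasubstituted C5=C10 enolate, whose O-triflation gives the enol triflate, as is known for 2,2,6-trisubstituted cyclohexanones.

Step 10
Reactants: 10 (5R,6S)-5-(tert-butyldimethylsilyloxy)-6-[(tert-butyldimethylsilyloxy)methyl]-2,6-dimethylcyclohex-1-en-1-yl trifluoromethanesulfonate; 11 tributyl(1-ethoxyvinyl)stannane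
Product: 13 1-{(5R,6S)-5-(tert-butyldimethylsilyloxy)-6-[(tert-butyldimethylsilyloxy)methyl]-2,6-dimethylcyclohex-1-en-1-yl}ethan-1-one, via ring A 2-ethoxydiene 12 (not isolated)
Conditions: Pd(PPh3)4 (5 mol %), LiCl, CuI (cat.), DMF, 80 °C; then 1 M aq. HCl, THF, 0 °C
Reagents that add atoms: water, O
Why: Stille coupling (oxidative addition of the enol triflate to zerovalent palladium, chloride-assisted transmetalation from tin, reductive elimination) forms the C5–C6 bond, and brief acid hydrolysis of the ethyl enol ether unmasks the C6 acetyl group without touching the silyl ethers.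

Step 11
Reactants: 13 1-{(5R,6S)-5-(tert-butyldimethylsilyloxy)-6-[(tert-butyldimethylsilyloxy)methyl]-2,6-dimethylcyclohex-1-en-1-yl}ethan-1-one
Product: 14 (5R,6S)-5-(tert-butyldimethylsilyloxy)-6-[(tert-butyldimethylsilyloxy)methyl]-1-[1-(tert-butyldimethylsilyloxy)vinyl]-2,6-dimethylcyclohex-1-ene
Conditions: LiN(iPr)2, THF, −78 °C; TBSOTf, −78 °C
Reagents that add atoms: tert-butyldimethylsilyl trifluoromethanesulfonate, CC(C)(C)[Si](C)(C)OS(=O)(=O)C(F)(F)F
Why: Kinetic deprotonation of the acetyl methyl group and O-silylation of the enolate give the cross-conjugated 2-silyloxydiene C10=C5–C6(OTBS)=C7.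

Step 12
Reactants: 14 (5R,6S)-5-(tert-butyldimethylsilyloxy)-6-[(tert-butyldimethylsilyloxy)methyl]-1-[1-(tert-butyldimethylsilyloxy)vinyl]-2,6-dimethylcyclohex-1-ene; 15 methyl but-2-ynoate
Product: 16 methyl 3α,6,19-tris(tert-butyldimethylsilyloxy)-12,13,14,15,16-pentanorlabda-5,8-dien-11-oate
Conditions: 15 (10 equiv), toluene, BHT (cat.), base-washed sealed tube, 150 °C
Reagents that add atoms: none
Why: The step is a thermal, concerted but asynchronous [4+2] cycloaddition of normal electron demand between the electron-rich diene C10=C5–C6(OTBS)=C7 and the ynoate; its closest known type is the Diels–Alder reaction of 2-silyloxy-1,3-dienes and of 1-vinylcyclohexenes with alkynoates, which gives 1,4-cyclohexadienes. Ring B (C5–C10) is closed by cycloaddition as a six-membered ring, the bonds C7–C8 and C9–C10 forming in the same step. The regiochemistry (ester 1,4 to the silyloxy group) follows from the large diene coefficient at C7, raised by the C6 silyloxy donor, which bonds to the β-carbon of the ynoate (C8, bearing the C17 methyl), so the ester-bearing carbon C9 goes to C10. The one new stereocentre, C10, is decided by the face of C5=C10 that the alkyne takes: in the ring A half-chair that holds 3α-OTBS and 4β-CH2OTBS trans-diaxial, the pseudoaxial CH2OTBS covers the β-face at the 1,3-related C10, so C9 should enter from the α-face and the C20 methyl ends β. A linear alkyne is the least demanding partner for the fully substituted terminus, and the adduct already contains the tetrasubstituted C8=C9 bond, the C11 carbon and the masked C6 ketone.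

Step 13
Reactants: 16 methyl 3α,6,19-tris(tert-butyldimethylsilyloxy)-12,13,14,15,16-pentanorlabda-5,8-dien-11-oate
Product: 17 methyl 3α,19-bis(tert-butyldimethylsilyloxy)-6-oxo-12,13,14,15,16-pentanorlabd-8-en-11-oate (5α-H)
Conditions: Bu4NF (1.05 equiv), AcOH, THF, −78 to −40 °C
Reagents that add atoms: none
Why: Fluoride cleaves the enol silyl ether far faster than the two alkyl silyl ethers, and the buffered enolate is protonated at C5 from the α-face, away from the β-axial C20 methyl and C19 CH2OTBS, to give the trans-fused 6-ketone, which is also the more stable C5 epimer.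

Step 14
Reactants: 17 methyl 3α,19-bis(tert-butyldimethylsilyloxy)-6-oxo-12,13,14,15,16-pentanorlabd-8-en-11-oate
Product: 18 methyl 3α,19-bis(tert-butyldimethylsilyloxy)-6β-hydroxy-12,13,14,15,16-pentanorlabd-8-en-11-oate
Conditions: NaBH4, MeOH/CH2Cl2, −20 to 0 °C
Reagents that add atoms: none
Why: Borohydride reduction: the β-face of the C6 carbonyl is blocked by the syn-axial C19 and C20 groups, so hydride should add from the α-face and give the axial 6β-alcohol, while the tetrasubstituted enoate is not reduced.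

Step 15
Reactants: 18 methyl 3α,19-bis(tert-butyldimethylsilyloxy)-6β-hydroxy-12,13,14,15,16-pentanorlabd-8-en-11-oate
Product: 19 3α,19-bis(tert-butyldimethylsilyloxy)-12,13,14,15,16-pentanorlabd-8-ene-6β,11-diol
Conditions: iBu2AlH (excess), CH2Cl2, −78 to 0 °C; aq. potassium sodium tartrate
Reagents that add atoms: none
Why: Hydride reduction of the conjugated ester by 1,2-addition gives the C11 allylic alcohol; the free 6β-hydroxyl only consumes one equivalent of hydride.

Step 16
Reactants: 19 3α,19-bis(tert-butyldimethylsilyloxy)-12,13,14,15,16-pentanorlabd-8-ene-6β,11-diol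
Product: 20 11-bromo-3α,19-bis(tert-butyldimethylsilyloxy)-12,13,14,15,16-pentanorlabd-8-en-6β-ol
Conditions: CBr4, PPh3, CH2Cl2, −20 °C; used without storage
Reagents that add atoms: carbon tetrabromide, BrC(Br)(Br)Br
Why: Appel reaction converts the primary allylic alcohol selectively, since the 6β-hydroxyl is flanked by two syn-axial groups and cannot close onto C11 without a bridgehead alkene.

Step 17
Reactants: 20 11-bromo-3α,19-bis(tert-butyldimethylsilyloxy)-12,13,14,15,16-pentanorlabd-8-en-6β-ol; 21 methyl acetoacetate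
Product: 22 methyl 3α,19-bis(tert-butyldimethylsilyloxy)-6β-hydroxy-13-oxo-14,15-dinorlabd-8-ene-12-carboxylate (C12 epimers)
Conditions: 21 (3 equiv), NaH (2.8 equiv), THF/DMF, 0 °C; then 20, rt
Reagents that add atoms: none
Why: Acetoacetic ester alkylation (SN2 of the preformed sodium enolate on the primary allylic bromide) forms C11–C12; the C12 centre is lost in the next step.

Step 18
Reactants: 22 methyl 3α,19-bis(tert-butyldimethylsilyloxy)-6β-hydroxy-13-oxo-14,15-dinorlabd-8-ene-12-carboxylate
Product: 23 3α,19-bis(tert-butyldimethylsilyloxy)-6β-hydroxy-14,15-dinorlabd-8-en-13-one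
Conditions: LiCl, H2O, DMSO, 140 °C
Reagents that add atoms: none
Why: Krapcho dealkoxycarbonylation (chloride attack on the methyl ester, loss of CO2, protonation) gives the methyl ketone under neutral conditions that spare the silyl ethers.

Step 19
Reactants: 23 3α,19-bis(tert-butyldimethylsilyloxy)-6β-hydroxy-14,15-dinorlabd-8-en-13-one; 24 allyl diethylphosphonoacetate
Product: 25 allyl (13E)-3α,19-bis(tert-butyldimethylsilyloxy)-6β-hydroxylabda-8,13-dien-15-oate
Conditions: 24 (4 equiv), NaH (3.8 equiv), THF, 0 °C; then 23, 0 to 50 °C; chromatographic removal of the 13Z isomer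
Reagents that add atoms: none
Why: Horner–Wadsworth–Emmons olefination of the methyl ketone gives the trisubstituted enoate, the reversible addition favouring the E isomer (chain trans to the ester); the allyl ester is chosen so that the acid can be freed last without touching the isovalerates.

Step 20
Reactants: 25 allyl (13E)-3α,19-bis(tert-butyldimethylsilyloxy)-6β-hydroxylabda-8,13-dien-15-oate
Product: 26 allyl (13E)-3α,6β,19-trihydroxylabda-8,13-dien-15-oate
Conditions: HF·pyridine, pyridine, THF, 0 °C to rt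
Reagents that add atoms: none
Why: Fluoride desilylation under buffered acidic conditions frees O3 and O19 together and leaves the allyl enoate and both alkenes untouched.

Step 21
Reactants: 26 allyl (13E)-3α,6β,19-trihydroxylabda-8,13-dien-15-oate
Product: 27 allyl (13E)-6β-hydroxy-3α,19-bis(3-methylbutanoyloxy)labda-8,13-dien-15-oate
Conditions: isovaleric anhydride (3 equiv), 4-(dimethylamino)pyridine, Et3N, CH2Cl2, 0 °C to rt
Reagents that add atoms: isovaleric anhydride, CC(C)CC(=O)OC(=O)CC(C)C
Why: Acyl transfer catalysed by 4-(dimethylamino)pyridine should acylate the primary C19 and the secondary 3α-hydroxyl, while the 6β-hydroxyl, syn-axial to both C19 and C20, is too hindered to react.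

Step 22
Reactants: 27 allyl (13E)-6β-hydroxy-3α,19-bis(3-methylbutanoyloxy)labda-8,13-dien-15-oate
Product: 28 (13E)-6β-hydroxy-3α,19-bis(3-methylbutanoyloxy)labda-8,13-dien-15-oic acid (CNP0333611.1)
Conditions: Pd(PPh3)4 (5 mol %), morpholine, THF, rt; dilute acid work-up
Reagents that add atoms: none
Why: Tsuji–Trost deallylation: zerovalent palladium ionises the allyl ester to a π-allyl complex that morpholine captures, which frees the C15 acid under conditions that leave the two isovalerates and the free 6β-hydroxyl alone.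

**Compound list**
1 | 2-methylcyclohexane-1,3-dione | CC1C(=O)CCCC1=O | starting material
2 | 2-(hydroxymethyl)-2-methylcyclohexane-1,3-dione | CC1(CO)C(=O)CCCC1=O | intermediate
3 | 2-[(tert-butyldimethylsilyloxy)methyl]-2-methylcyclohexane-1,3-dione | CC1(CO[Si](C)(C)C(C)(C)C)C(=O)CCCC1=O | intermediate
4 | (2R,3R)-2-[(tert-butyldimethylsilyloxy)methyl]-3-hydroxy-2-methylcyclohexan-1-one | O=C1CCC[C@@H](O)[C@@]1(C)CO[Si](C)(C)C(C)(C)C | intermediate
5 | (1R,2S,3R)-2-[(tert-butyldimethylsilyloxy)methyl]-3-hydroxy-2-methylcyclohexyl acetate | CC(=O)O[C@@H]1CCC[C@@H](O)[C@]1(C)CO[Si](C)(C)C(C)(C)C | intermediate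
6 | (1R,2R,3R)-3-(tert-butyldimethylsilyloxy)-2-[(tert-butyldimethylsilyloxy)methyl]-2-methylcyclohexyl acetate | CC(=O)O[C@@H]1CCC[C@@H](O[Si](C)(C)C(C)(C)C)[C@]1(C)CO[Si](C)(C)C(C)(C)C | intermediate
7 | (1R,2R,3R)-3-(tert-butyldimethylsilyloxy)-2-[(tert-butyldimethylsilyloxy)methyl]-2-methylcyclohexan-1-ol | O[C@@H]1CCC[C@@H](O[Si](C)(C)C(C)(C)C)[C@]1(C)CO[Si](C)(C)C(C)(C)C | intermediate
8 | (2S,3R)-3-(tert-butyldimethylsilyloxy)-2-[(tert-butyldimethylsilyloxy)methyl]-2-methylcyclohexan-1-one | O=C1CCC[C@@H](O[Si](C)(C)C(C)(C)C)[C@]1(C)CO[Si](C)(C)C(C)(C)C | intermediate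
9 | (2S,3R,6RS)-3-(tert-butyldimethylsilyloxy)-2-[(tert-butyldimethylsilyloxy)methyl]-2,6-dimethylcyclohexan-1-one | CC1CC[C@@H](O[Si](C)(C)C(C)(C)C)[C@](C)(CO[Si](C)(C)C(C)(C)C)C1=O | intermediate
10 | (5R,6S)-5-(tert-butyldimethylsilyloxy)-6-[(tert-butyldimethylsilyloxy)methyl]-2,6-dimethylcyclohex-1-en-1-yl trifluoromethanesulfonate | FC(F)(F)S(=O)(=O)OC1=C(C)CC[C@@H](O[Si](C)(C)C(C)(C)C)[C@]1(C)CO[Si](C)(C)C(C)(C)C | intermediate
11 | tributyl(1-ethoxyvinyl)stannane | CCCC[Sn](CCCC)(CCCC)C(=C)OCC | starting material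
12 | ring A 2-ethoxydiene, (5R,6S)-5-(tert-butyldimethylsilyloxy)-6-[(tert-butyldimethylsilyloxy)methyl]-1-(1-ethoxyvinyl)-2,6-dimethylcyclohex-1-ene | C=C(OCC)C1=C(C)CC[C@@H](O[Si](C)(C)C(C)(C)C)[C@]1(C)CO[Si](C)(C)C(C)(C)C | intermediate (not isolated)
13 | 1-{(5R,6S)-5-(tert-butyldimethylsilyloxy)-6-[(tert-butyldimethylsilyloxy)methyl]-2,6-dimethylcyclohex-1-en-1-yl}ethan-1-one | CC(=O)C1=C(C)CC[C@@H](O[Si](C)(C)C(C)(C)C)[C@]1(C)CO[Si](C)(C)C(C)(C)C | intermediate
14 | ring A 2-silyloxydiene, (5R,6S)-5-(tert-butyldimethylsilyloxy)-6-[(tert-butyldimethylsilyloxy)methyl]-1-[1-(tert-butyldimethylsilyloxy)vinyl]-2,6-dimethylcyclohex-1-ene | C=C(O[Si](C)(C)C(C)(C)C)C1=C(C)CC[C@@H](O[Si](C)(C)C(C)(C)C)[C@]1(C)CO[Si](C)(C)C(C)(C)C | intermediate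
15 | methyl but-2-ynoate | CC#CC(=O)OC | starting material
16 | methyl 3α,6,19-tris(tert-butyldimethylsilyloxy)-12,13,14,15,16-pentanorlabda-5,8-dien-11-oate | CC1=C(C(=O)OC)[C@@]2(C)CC[C@@H](O[Si](C)(C)C(C)(C)C)[C@](C)(CO[Si](C)(C)C(C)(C)C)C2=C(O[Si](C)(C)C(C)(C)C)C1 | intermediate
17 | methyl 3α,19-bis(tert-butyldimethylsilyloxy)-6-oxo-12,13,14,15,16-pentanorlabd-8-en-11-oate | CC1=C(C(=O)OC)[C@@]2(C)CC[C@@H](O[Si](C)(C)C(C)(C)C)[C@](C)(CO[Si](C)(C)C(C)(C)C)[C@@H]2C(=O)C1 | intermediate
18 | methyl 3α,19-bis(tert-butyldimethylsilyloxy)-6β-hydroxy-12,13,14,15,16-pentanorlabd-8-en-11-oate | CC1=C(C(=O)OC)[C@@]2(C)CC[C@@H](O[Si](C)(C)C(C)(C)C)[C@](C)(CO[Si](C)(C)C(C)(C)C)[C@@H]2[C@H](O)C1 | intermediate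
19 | 3α,19-bis(tert-butyldimethylsilyloxy)-12,13,14,15,16-pentanorlabd-8-ene-6β,11-diol | CC1=C(CO)[C@@]2(C)CC[C@@H](O[Si](C)(C)C(C)(C)C)[C@](C)(CO[Si](C)(C)C(C)(C)C)[C@@H]2[C@H](O)C1 | intermediate
20 | 11-bromo-3α,19-bis(tert-butyldimethylsilyloxy)-12,13,14,15,16-pentanorlabd-8-en-6β-ol | CC1=C(CBr)[C@@]2(C)CC[C@@H](O[Si](C)(C)C(C)(C)C)[C@](C)(CO[Si](C)(C)C(C)(C)C)[C@@H]2[C@H](O)C1 | intermediate
21 | methyl acetoacetate | CC(=O)CC(=O)OC | starting material
22 | methyl 3α,19-bis(tert-butyldimethylsilyloxy)-6β-hydroxy-13-oxo-14,15-dinorlabd-8-ene-12-carboxylate | CC1=C(CC(C(C)=O)C(=O)OC)[C@@]2(C)CC[C@@H](O[Si](C)(C)C(C)(C)C)[C@](C)(CO[Si](C)(C)C(C)(C)C)[C@@H]2[C@H](O)C1 | intermediate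
23 | 3α,19-bis(tert-butyldimethylsilyloxy)-6β-hydroxy-14,15-dinorlabd-8-en-13-one | CC1=C(CCC(C)=O)[C@@]2(C)CC[C@@H](O[Si](C)(C)C(C)(C)C)[C@](C)(CO[Si](C)(C)C(C)(C)C)[C@@H]2[C@H](O)C1 | intermediate
24 | allyl diethylphosphonoacetate | CCOP(=O)(CC(=O)OCC=C)OCC | starting material
25 | allyl (13E)-3α,19-bis(tert-butyldimethylsilyloxy)-6β-hydroxylabda-8,13-dien-15-oate | CC1=C(CC/C(C)=C/C(=O)OCC=C)[C@@]2(C)CC[C@@H](O[Si](C)(C)C(C)(C)C)[C@](C)(CO[Si](C)(C)C(C)(C)C)[C@@H]2[C@H](O)C1 | intermediate
26 | allyl (13E)-3α,6β,19-trihydroxylabda-8,13-dien-15-oate | CC1=C(CC/C(C)=C/C(=O)OCC=C)[C@@]2(C)CC[C@@H](O)[C@](C)(CO)[C@@H]2[C@H](O)C1 | intermediate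
27 | allyl (13E)-6β-hydroxy-3α,19-bis(3-methylbutanoyloxy)labda-8,13-dien-15-oate | CC1=C(CC/C(C)=C/C(=O)OCC=C)[C@@]2(C)CC[C@@H](OC(=O)CC(C)C)[C@](C)(COC(=O)CC(C)C)[C@@H]2[C@H](O)C1 | intermediate
28 | (13E)-6β-hydroxy-3α,19-bis(3-methylbutanoyloxy)labda-8,13-dien-15-oic acid (CNP0333611.1) | CC1=C(CC/C(C)=C/C(=O)O)[C@@]2(C)CC[C@@H](OC(=O)CC(C)C)[C@](C)(COC(=O)CC(C)C)[C@@H]2[C@H](O)C1 | target

**Step count**
Total steps: 22. Longest linear sequence: 22 steps (1 to 28); compounds 11, 15, 21 and 24 are bought.

**Steps most likely to fail, with fallbacks**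

Step 12 carries the main risk. The cycloaddition may be too slow at the fully substituted C10 terminus, so that a [1,5]-hydrogen shift of the diene or loss of the enol silyl group competes at the temperature needed, and the alkyne may discriminate poorly between the two faces of C5=C10. The fallback sets out from diene 14 and uses the more electrophilic but-2-ynal (from but-2-yn-1-ol and MnO2) as dienophile in toluene at 80 °C, where face discrimination should be better, to give the aldehyde cycloadduct F1. Fluoride cleavage of the enol silyl ether (Bu4NF, AcOH, −78 °C) would give the 6-oxo aldehyde F2. NaBH4 with CeCl3 would then reduce the C6 ketone from the α-face and the aldehyde in one operation, which comes back to the route at diol 19 and bypasses 16 to 18.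

In step 3 the hydride may be delivered syn to the CH2OTBS branch, or with little discrimination between the two faces of the carbonyl, so that the hydroxyl ends trans to CH2OTBS. The fallback sets out from dione 3: the same oxazaborolidine still fixes the carbinol carbon as R, and the product is then the trans ketol F3, in which the carbinol carbon is already C3 and the remaining ketone is C5. After separation, F3 would be silylated directly (TBSOTf, 2,6-lutidine) and comes back to the route at ketone 8 without the oxygen transposition of steps 4 to 7. Either diastereomer of the reduction therefore leads to the same enantiomer of 8.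

In step 4 hemiacetal formation and hydride transfer at the ketone next to the quaternary carbon may be slow, and acyl migration or retro-aldol opening of the β-hydroxy ketone may take over. The fallback sets out from ketol 4: acetylation (Ac2O, 4-(dimethylamino)pyridine, pyridine) would give the keto acetate F4, and HF·pyridine would free the primary alcohol to give the hydroxymethyl ketone F5. Hydroxyl-directed reduction with Me4NBH(OAc)3 (MeCN/AcOH, −20 °C), in which hydride is delivered within an alkoxyborohydride from the face of the CH2OH branch, would give the diol acetate F6 with the new hydroxyl trans to CH2OH. Double silylation (TBSOTf, 2,6-lutidine) comes back to the route at 6.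

**Further compounds**
F1 | step 12 | 3α,6,19-tris(tert-butyldimethylsilyloxy)-12,13,14,15,16-pentanorlabda-5,8-dien-11-al | CC1=C(C=O)[C@@]2(C)CC[C@@H](O[Si](C)(C)C(C)(C)C)[C@](C)(CO[Si](C)(C)C(C)(C)C)C2=C(O[Si](C)(C)C(C)(C)C)C1
F2 | step 12 | 3α,19-bis(tert-butyldimethylsilyloxy)-6-oxo-12,13,14,15,16-pentanorlabd-8-en-11-al | CC1=C(C=O)[C@@]2(C)CC[C@@H](O[Si](C)(C)C(C)(C)C)[C@](C)(CO[Si](C)(C)C(C)(C)C)[C@@H]2C(=O)C1
F3 | step 3 | (2S,3R)-2-[(tert-butyldimethylsilyloxy)methyl]-3-hydroxy-2-methylcyclohexan-1-one | O=C1CCC[C@@H](O)[C@]1(C)CO[Si](C)(C)C(C)(C)C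
F4 | step 4 | (1R,2R)-2-[(tert-butyldimethylsilyloxy)methyl]-2-methyl-3-oxocyclohexyl acetate | O=C1CCC[C@@H](OC(C)=O)[C@@]1(C)CO[Si](C)(C)C(C)(C)C
F5 | step 4 | (1R,2R)-2-(hydroxymethyl)-2-methyl-3-oxocyclohexyl acetate | O=C1CCC[C@@H](OC(C)=O)[C@@]1(C)CO
F6 | step 4 | (1R,2S,3R)-3-hydroxy-2-(hydroxymethyl)-2-methylcyclohexyl acetate | CC(=O)O[C@@H]1CCC[C@@H](O)[C@]1(C)CO
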